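Late in the dawn run L moves just from 0.6987 M to 0.7047 M between 38 min and 48 min, which is 0.0953 M short of the X charged. So the dawn run flattens below its charge, and the spring run, with less Z than X, raises the question of its own roof.

| flask | X | Z | G | time |
|---|---|---|---|---|
| midnight | 0.800 M | 2.40 M | 0.0400 M |  |
| dawn | 0.800 M | 2.40 M | 0.120 M |  |
| winter | 0.800 M | 1.20 M | 0.0400 M |  |
| dusk | 1.20 M | 2.40 M | 0.0400 M |  |
| spring | 0.800 M | 0.520 M | 0.0400 M | 48 min |

| run | time / min | [L] / M |
|---|---|---|
| midnight run | 9.6 | 0.1265 |
| midnight run | 19 | 0.2508 |
| midnight run | 29 | 0.3582 |
| midnight run | 38 | 0.4296 |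
| midnight run | 48 | 0.4904 |
| dawn run | 9.6 | 0.3526 |
| dawn run | 19 | 0.5930 |
| dawn run | 29 | 0.6792 |
| dawn run | 38 | 0.6987 |
| dawn run | 48 | 0.7047 |
| winter run | 9.6 | 0.1080 |
| winter run | 19 | 0.2083 |
| winter run | 29 | 0.3139 |
| winter run | 38 | 0.3903 |
| winter run | 48 | 0.4519 |
| dusk run | 9.6 | 0.1359 |
| dusk run | 19 | 0.2725 |
| dusk run | 29 | 0.4094 |
| dusk run | 38 | 0.5195 |
| dusk run | 48 | 0.6172 |

(each reading ± 0.002 M)

- Overall: X + Z -> L, with G as catalyst.
- Constant volume, constant temperature.
- Readings of a species count what is bound in complexes too.
- "The second partner" is Z.
- An order is taken over about fifteen percent of the charge, up and down.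

1. the power of [G] that the first rate follows, about the charge of the midnight run; measure it at two percent of X made into L
2. the power of [X] that the first rate follows, about the charge of the midnight run; measure it at two percent of X made into L (one fixed amount of L, the same in the runs compared)
3. L in the spring run at 48 min, as a share of the X charged

What is the roof in the spring run? Z is charged at 0.520 M against 0.800 M of X, so by the charges Z is the limiting reagent and L cannot pass 65.0% of the X charged.

Does the spring run get near that roof by 48 min? That depends on how much the rate feels Z. I call the Z order, 0.228, the power of [Z] that L follows at the first reading, taken from the winter run against the midnight run. On this scale, zero means L ignores Z and 1 means L follows Z in step. The winter run has half the Z of the midnight run, yet at 9.6 min its L is 0.854 of the midnight run's L. The order therefore sits near the zero end.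

How much does so weak an order cost when Z falls so far? At the spring charge, the drag on the midnight run's 0.4904 M is the ratio of the Z charges raised to that order, 0.705. As a first estimate that gives 0.346 M and leaves 0.174 M of Z. Z is then better taken at the geometric middle of its fall, 0.301 M, which gives 0.305 M. I commit to 38.1% of the X charged.

The forecast gives 0.96 in G, 0.2 in X and 34% for the spring run, with the remark on the dawn plateau, “I read that as reversibility”. My spring figure is higher than the forecast's.

The flask gives 0.85 in G, 0.20 in X and 42.7% for the spring run.

    G + X → GX (1.356 /M/min)
    GX + Z → Wa (5.940 /M/min)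
    Wa → L + G (0.8640 /min)
    X → Gu (0.01248 /min)
    GX + X ⇌ GX2, settled at all times (9.000 /M)

G carrying X as GX must meet Z, while further X can pair GX into GX2. That pairing lifts the apparent order in Z about the midnight charge from 0.025 to 0.21; my Z order, read over the wider step to the winter run, was 0.228. Put through the spring charge as before, the order with the pairing taken away gives a drag of 0.963, against 0.730 with it. Without the pairing, the spring run reaches 57.2% instead of 42.7%.

The data were generated by integration for substances that don't exist, noise included.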